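Positions are given in labdane numbering throughout: C10 is the quaternary ring carbon, C5 the ring carbon that carries C6, and C9 the carbon α to C8.

## The problem

The target is the 6α-angelate of (13R)-labd-14-ene-6α,8α,13-triol. It is a trans-fused decalin (rings A and B) with an axial methyl on quaternary C10, a gem-dimethyl C4, and an equatorial chain at C9 that ends in a tertiary vinyl carbinol.

Five stereocentres are contiguous on ring B (C5, C6, C8, C9, C10). C10 is quaternary and cannot be repaired, so it needs an absolute method; it is also the only ring centre from which the others can be derived. C13 is too far from the ring for substrate control and is best taken from the chiral pool.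

C8 is a tertiary carbinol with an axial (β) methyl. A methyl nucleophile would attack an 8-ketone from the open α face and give the wrong epimer, so oxygen, not carbon, has to be delivered from the α face.

Three groups limit the reagents. The tertiary allylic C13 carbinol ionises in acid. The angelate isomerises to the tiglate and does not survive hydride, so it must go on late. Any 6-oxygenated 8-ketone is a β-hydroxy ketone that can lose water.

The enabling feature is that O6 is β to C8. With C8 as a ketone (the 17-nor compound), ring B is the aldol of a C8 methyl ketone (C7 is its methyl) with a C6 aldehyde on C5 of ring A. This 1,5-keto aldehyde can close only a six-membered ring. In the open form C5 and C9 are α to carbonyl groups and C6 is formed reversibly, so all three can relax against C10.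

## Retrosynthesis

**Ester and silyl group.** Target 29 is cut at the C13 silyl ether (28) and then at the O6–acyl bond, giving diol 25 and angelic acid 26. The ester goes on after the last hydride step. The C13 hydroxyl stays silylated during acylation, so only a secondary hydroxyl competes with the tertiary C8 hydroxyl. The forward reaction must transfer the angeloyl group without Z-to-E isomerisation.

**C8 carbinol.** The C8–O and C8–C17 bonds of 25 are traced to epoxide 24, exocyclic alkene 23 and ketone 20 (through its TMS ether 21). Cutting C8–CH3 directly would need axial methyl attack past the C10 methyl. The detour through methylenation, α-face epoxidation and hydride opening at C17 gives the 8α-hydroxyl. It costs four steps and asks for α-face selectivity and preference for the 1,1-disubstituted alkene over the vinyl group.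

**Ring B (key cut).** The C6–C7 bond of 20 is cut to keto aldehyde 19. This removes ring B and the stereocentres C5, C6 and C9, leaving a monocyclic ring A with only C10 and C13 defined. Cutting C5–C6 or C9–C10 instead would break a bond at a quaternary or doubly neopentyl carbon. The forward reaction must add without dehydrating and must let C5, C6 and C9 equilibrate.

**Carbonyl groups of 19.** The aldehyde is traced to a primary alcohol and the methyl ketone (C7–C8 bond) to a nitrile, giving hydroxy nitrile 16 via hydroxy ketone 18. A nitrile at C8 makes C9 the only acidic carbon and accepts one methyl group only. C6 is kept as an alcohol because an epoxide or free aldehyde at C6 would not survive next to a C8 ketone under acid or organolithium reagents. The final unmasking is then a neutral oxidation that the C13 silyl ether tolerates.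

**C9–C11 bond.** Nitrile 16 is cut into ring fragment 9 and iodide 15. This is the only chain bond whose formation leaves C13 untouched, so the chain stereocentre arrives finished. The cuts at C11–C12 or C12–C13 would put a leaving group β to the silyloxy carbon or create C13 without control. The forward reaction is alkylation of a carbanion next to quaternary C10.

**Chain fragment.** Iodide 15 is traced through acid 13 and silyl ether 11 to (R)-linalool 10. Linalool has the C13 carbinol in the right configuration, but cleavage of its trisubstituted alkene leaves one carbon too many. That carbon is removed as CO2 in a decarboxylative iodination.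

**Ring fragment.** Hydroxy nitrile 9 is traced to epoxy nitrile 7 (C6 comes from an epoxide by hydride shift), then to allyl epoxide 5 (CH2CN from the allyl group), then to allyl ketone 4 (C5–C6 bond by ylide addition). The ring ketone of 4 cannot enolise, so a one-carbon nucleophile has no competing pathway. Doing the rearrangement before a C8 carbonyl exists avoids participation by that carbonyl.

**Quaternary C10.** Ketone 4 is cut at C9–C10 to enol carbonate 3, made from 2,2,6-trimethylcyclohexanone 1 and allyl chloroformate 2. A catalytic asymmetric allylation sets the one centre that everything else depends on.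

## Roads not taken

**Alternative 1:** Ring B is cut at C7–C8 and C9–C10 as an intramolecular Diels–Alder reaction. A but-2-ynoate is tethered through a temporary oxygen at C1 (ester A1), and heating gives the tricyclic dienyl lactone A2.
- Merits: two C–C bonds, ring B and the quaternary C10 form in one irreversible step. C10 is relayed from a simple secondary carbinol. C11 and C17 arrive as carboxyl and methyl.
- Weak points: the diene terminus C10 is fully substituted and the s-cis diene is crowded by the C4 gem-dimethyl group. A2 still lacks every ring B stereocentre of the target. The C5=C6 and C8=C9 alkenes must become 5α-H/6α-OH and 8α-OH/9α-H, and hydrating a tetrasubstituted alkene with that outcome has no reliable solution. The C1 oxygen must be removed, and the chain must be grown from C11 with C13 made without control.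
- Comparison: in the ring-forming step this road is better than the chosen plan, because it does not depend on an equilibrium. The chosen plan sets against it that C5, C6 and C9 come from one operation, that no oxygen has to be deleted, and that C13 comes from linalool.

**Alternative 2:** The C9–C10 bond is cut as an Ireland–Claisen rearrangement. The silyl ketene acetal of δ-lactone A3 (a mevalonolactone-type ring carrying the ring A cyclohexenyl group on its O–CH carbon) rearranges to cyclohexene acid A4.
- Merits: C10 and C9 are set by chirality transfer. The C8 tertiary carbinol, with methyl and oxygen, is present from the start; this is better than the chosen plan, which spends steps 13 to 16 on C8. The C5=C6 alkene could take 5α-H and 6α-OH in one α-face hydroboration.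
- Weak points: the enolate must be formed on a lactone with a β-silyloxy group, which invites elimination. The new bond is made to a fully substituted alkene carbon flanked by the gem-dimethyl group, in a boat forced by the lactone. C9 comes out with the carboxyl α and must be inverted. The chain still has to be built from C11.
- Comparison: the chosen plan has no elimination-prone enolate, no congested sigmatropic bond formation and no C9 inversion. It pays with the longer C8 sequence and its reliance on thermodynamic control.

**Alternative 3:** Ring A is cut at C1–C10 and C4–C5 as an enantioselective Diels–Alder reaction. A chiral Lewis acid joins quinone A5 and diene A6 to give the cis-fused adduct A7, whose quinone ring becomes ring B.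
- Merits: two cheap flat compounds give an enantioenriched bicycle with C10, the C6 oxygen and the C8 methyl in one catalytic step. No other road reaches the core as quickly.
- Weak points: A6 has a disubstituted terminus and reaches the s-cis form poorly, so it is a weak diene. The quinone regiochemistry must be controlled. After the cycloaddition C9 is a ketone that must become a CH with the chain equatorial, C5 must be epimerised, the ring A alkene removed and the ene-dione turned into the 8α-carbinol. C13 is again uncontrolled.
- Comparison: A7 is reached faster than 20. The chosen plan attaches the finished chain before ring B closes and needs far fewer redox corrections afterwards.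

Key step: step 12

Assumption: with the (S)-configured PHOX ligand this allylation gives (S)-2-allyl-2-alkylcyclohexanones, so the (R)-ligand is specified for (R)-4. If the sense is the reverse, the other ligand enantiomer is used and nothing else changes.

Remark on stereochemistry: compounds 5 to 9 and 16 to 19 are carried as epimer mixtures at C5 (and C9 from 16 on). Step 12 is designed to converge them. Their SMILES leave these centres open.

## Route

Step 1
Reactants: 1 2,2,6-trimethylcyclohexanone; 2 allyl chloroformate
Product: 3 allyl 2,6,6-trimethylcyclohex-1-en-1-yl carbonate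
Conditions: LiN(SiMe3)2, THF, 0 °C; then 2, −78 °C to rt
Reagents that add atoms: none
Why: The ketone can enolise only toward C6, and the lithium enolate of this hindered ketone is acylated on oxygen by the chloroformate (enol carbonate formation), which stores the enolate regiochemistry for the next step.

Step 2
Reactants: 3 allyl 2,6,6-trimethylcyclohex-1-en-1-yl carbonate
Product: 4 (2R)-2,6,6-trimethyl-2-(prop-2-en-1-yl)cyclohexan-1-one
Conditions: Pd2(dba)3 (2.5 mol %), (R)-t-BuPHOX [(R)-4-tert-butyl-2-(2-diphenylphosphinophenyl)-4,5-dihydrooxazole] (6 mol %), THF, 25 °C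
Reagents that add atoms: none
Why: Decarboxylative asymmetric allylic alkylation (Tsuji allylation): zerovalent palladium ionises the allyl carbonate, CO2 is lost and the PHOX-bound allylpalladium enolate collapses to the α-quaternary ketone. The ligand alone sets C10, and the (R)-ligand is taken so that the allyl group enters the face that gives (R)-4.

Step 3
Reactants: 4 (2R)-2,6,6-trimethyl-2-(prop-2-en-1-yl)cyclohexan-1-one
Product: 5 (4R)-4,8,8-trimethyl-4-(prop-2-en-1-yl)-1-oxaspiro[2.5]octane (both spiro epimers)
Conditions: Me3S+ I−, n-BuLi, THF, 0 °C to rt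
Reagents that add atoms: trimethylsulfonium iodide, C[S+](C)C.[I-]
Why: Corey–Chaykovsky epoxidation; the small, irreversibly adding sulfonium ylide suits a hindered ketone that cannot enolise. The new spiro centre forms without control, which does not matter because step 5 erases it.

Step 4
Reactants: 5 (4R)-4,8,8-trimethyl-4-(prop-2-en-1-yl)-1-oxaspiro[2.5]octane
Product: 7 2-[(4R)-4,8,8-trimethyl-1-oxaspiro[2.5]octan-4-yl]acetonitrile (both spiro epimers), via epoxy aldehyde 6 (not isolated)
Conditions: O3, CH2Cl2/MeOH, −78 °C; Me2S; then I2, aq. NH3, THF, rt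
Reagents that add atoms: ammonia, N
Why: Ozonolysis cleaves the only alkene to the aldehyde, and iodine in aqueous ammonia converts it through the N-iodo aldimine into the nitrile (oxidative aldehyde-to-nitrile conversion); the hindered epoxide is inert to both. The nitrile makes C9 the only acidic carbon and is a masked C8 acyl group.

Step 5
Reactants: 7 2-[(4R)-4,8,8-trimethyl-1-oxaspiro[2.5]octan-4-yl]acetonitrile
Product: 9 2-[(1R)-2-(hydroxymethyl)-1,3,3-trimethylcyclohexyl]acetonitrile (both C2 epimers), via cyano aldehyde 8 (not isolated)
Conditions: BF3·OEt2 (0.1 equiv), CH2Cl2, −78 to 0 °C; then MeOH, NaBH4, 0 °C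
Reagents that add atoms: none
Why: Meinwald rearrangement: BF3 opens the epoxide at tertiary C5 and a 1,2-hydride shift from C6 gives the aldehyde, the cation having no other β-hydrogen and the nitrile being a spectator; borohydride then reduces the aldehyde in the same flask. C5 forms as a mixture, accepted because step 12 equilibrates it, and C6 is kept at the alcohol level so that it survives the carbanion chemistry.

Step 6
Reactants: 10 (R)-linalool
Product: 11 triethyl{[(3R)-3,7-dimethylocta-1,6-dien-3-yl]oxy}silane
Conditions: Et3SiOTf, 2,6-lutidine, CH2Cl2, −78 to 0 °C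
Reagents that add atoms: triethylsilyl trifluoromethanesulfonate, CC[Si](CC)(CC)OS(=O)(=O)C(F)(F)F
Why: Silylation of a tertiary alcohol with a silyl triflate and a hindered base; the TES ether shields the ionisable allylic carbinol and is still removable by fluoride at the end.

Step 7
Reactants: 11 triethyl{[(3R)-3,7-dimethylocta-1,6-dien-3-yl]oxy}silane
Product: 13 (4R)-4-methyl-4-[(triethylsilyl)oxy]hex-5-enoic acid, via aldehyde 12 (not isolated)
Conditions: O3 (1 equiv), pyridine, CH2Cl2/MeOH, −78 °C; Me2S; then NaClO2, NaH2PO4, 2-methyl-2-butene, t-BuOH/H2O, 0 °C to rt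
Reagents that add atoms: ozone, [O-][O+]=O; sodium chlorite, [Na+].[O-]Cl=O
Why: Ozone attacks the electron-rich trisubstituted alkene far faster than the vinyl group beside the silyloxy quaternary carbon (chemoselective ozonolysis), and Pinnick oxidation takes the aldehyde to the acid without touching the vinyl group.

Step 8
Reactants: 13 (4R)-4-methyl-4-[(triethylsilyl)oxy]hex-5-enoic acid
Product: 15 triethyl{[(3R)-5-iodo-3-methylpent-1-en-3-yl]oxy}silane, via thiohydroxamate ester 14 (not isolated)
Conditions: N-hydroxypyridine-2-thione, DCC, DMAP (cat.), CH2Cl2, rt, dark; then CHI3, benzene, hν (tungsten lamp), rt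
Reagents that add atoms: iodoform, IC(I)I
Why: Barton decarboxylative iodination: photolysis of the thiohydroxamate ester gives the primary alkyl radical after loss of CO2, and this abstracts iodine from iodoform. It removes the one carbon by which linalool is too long and leaves C13 untouched.

Step 9
Reactants: 9 2-[(1R)-2-(hydroxymethyl)-1,3,3-trimethylcyclohexyl]acetonitrile; 15 triethyl{[(3R)-5-iodo-3-methylpent-1-en-3-yl]oxy}silane
Product: 16 (5R)-2-[(1R)-2-(hydroxymethyl)-1,3,3-trimethylcyclohexyl]-5-methyl-5-[(triethylsilyl)oxy]hept-6-enenitrile (epimers at chain C2 and ring C2)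
Conditions: LiN(iPr)2 (2.3 equiv), THF, −78 to 0 °C; then 15, DMPU, −78 °C to rt
Reagents that add atoms: none
Why: Alkylation of a nitrile-stabilised carbanion (formed beside the lithium alkoxide) with a primary iodide; the slim, highly nucleophilic cyano carbanion tolerates the neighbouring quaternary C10. C9 forms as a mixture that step 12 equilibrates, and diastereomers stemming from the minor enantiomer of 4 can be removed from here on.

Step 10
Reactants: 16 (5R)-2-[(1R)-2-(hydroxymethyl)-1,3,3-trimethylcyclohexyl]-5-methyl-5-[(triethylsilyl)oxy]hept-6-enenitrile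
Product: 18 (6R)-3-[(1S)-2-(hydroxymethyl)-1,3,3-trimethylcyclohexyl]-6-methyl-6-[(triethylsilyl)oxy]oct-7-en-2-one (epimer mixture; in equilibrium with its cyclic hemiketal; ring descriptor changed by priority only), via ketimine 17 (not isolated)
Conditions: MeLi (4 equiv), Et2O, 0 °C to rt; then aq. NH4Cl, rt
Reagents that add atoms: methyllithium, [Li]C; water, O
Why: Methyllithium adds to the nitrile to give an N-lithio ketimine that cannot add a second time, and hydrolysis releases the methyl ketone (nitrile-to-ketone conversion); the first equivalent only deprotonates the hydroxyl.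

Step 11
Reactants: 18 (6R)-3-[(1S)-2-(hydroxymethyl)-1,3,3-trimethylcyclohexyl]-6-methyl-6-[(triethylsilyl)oxy]oct-7-en-2-one
Product: 19 (2S)-2,6,6-trimethyl-2-[(6R)-6-methyl-2-oxo-6-[(triethylsilyl)oxy]oct-7-en-3-yl]cyclohexane-1-carbaldehyde (epimers at ring C1 and chain C3, that is C5 and C9)
Conditions: Dess–Martin periodinane, pyridine, CH2Cl2, 0 °C to rt
Reagents that add atoms: none
Why: Dess–Martin oxidation of the primary alcohol of the open-chain form; the hemiketal has no carbinol hydrogen and drains through that form. Neutral, non-enolising conditions keep the TES ether and deliver the keto aldehyde without premature aldol reaction.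

Step 12
Reactants: 19 (2S)-2,6,6-trimethyl-2-[(6R)-6-methyl-2-oxo-6-[(triethylsilyl)oxy]oct-7-en-3-yl]cyclohexane-1-carbaldehyde
Product: 20 (13R)-6α-hydroxy-13-[(triethylsilyl)oxy]-17-norlabd-14-en-8-one
Conditions: NaOMe (0.3 equiv), MeOH, 0 °C to rt
Reagents that add atoms: none
Why: Methoxide reversibly forms the C7 enolate of the C8 methyl ketone, which adds to the C6 aldehyde on C5 and forms C6–C7; this is the base-mediated intramolecular aldol addition of a 1,5-keto aldehyde to a 3-hydroxycyclohexanone, a known reaction type. Ring B closes in the 6-(enolexo)-exo-trig mode through a chair with the C10 methyl axial. C6 is set by reversible retro-aldol and aldol steps, the hydroxyl settling equatorial (α), away from the syn-axial C10 and C4 β-methyl groups. C9 is α to the C8 ketone and equilibrates by enolisation to the equatorial chain. C5 is not acidic in the closed product and is corrected only by retro-aldol opening to 19, where the aldehyde α-hydrogen exchanges; the trans-fused decalin with C5–C6, C9–C11 and C6–O all equatorial is expected to be the thermodynamic sink fixed by quaternary C10. The step needs addition without dehydration: the equatorial 6α-hydroxyl of the trans-fused product is poorly aligned with the C7–C8 enolate, so E1cB loss of water is slow for the wanted isomer and is further restrained by low temperature and substoichiometric base. Regiochemistry is secured by ring size, since the C9 or C5 enolates could close only four-membered rings.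

Step 13
Reactants: 20 (13R)-6α-hydroxy-13-[(triethylsilyl)oxy]-17-norlabd-14-en-8-one
Product: 21 (13R)-13-[(triethylsilyl)oxy]-6α-[(trimethylsilyl)oxy]-17-norlabd-14-en-8-one
Conditions: Me3SiCl, imidazole, CH2Cl2, 0 °C
Reagents that add atoms: chlorotrimethylsilane, C[Si](C)(C)Cl
Why: Silylation of the secondary alcohol; the TMS ether stops retro-aldol cleavage of the alkoxide under the ylide and is the one silyl group that mild methanolysis removes beside the tertiary TES ether.

Step 14
Reactants: 21 (13R)-13-[(triethylsilyl)oxy]-6α-[(trimethylsilyl)oxy]-17-norlabd-14-en-8-one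
Product: 23 (13R)-13-[(triethylsilyl)oxy]labda-8(17),14-dien-6α-ol, via trimethylsilyl ether 22 (not isolated)
Conditions: Ph3PCH3+ Br−, KOtBu, toluene, 0 to 80 °C; then K2CO3, MeOH, rt
Reagents that add atoms: methyltriphenylphosphonium bromide, C[P+](c1ccccc1)(c1ccccc1)c1ccccc1.[Br-]
Why: Wittig methylenation of the hindered 8-ketone, the usual reaction of 8-oxo-17-norlabdanes; the equatorial silyloxy group is poorly placed for β-elimination and C9 already has its stable configuration. Basic methanol then cleaves only the TMS ether.

Step 15
Reactants: 23 (13R)-13-[(triethylsilyl)oxy]labda-8(17),14-dien-6α-ol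
Product: 24 (13R)-8α,17-epoxy-13-[(triethylsilyl)oxy]labd-14-en-6α-ol
Conditions: mCPBA (1.05 equiv), NaHCO3, CH2Cl2, 0 °C
Reagents that add atoms: 3-chloroperbenzoic acid, OOC(=O)c1cccc(Cl)c1
Why: Peracid epoxidation; the 1,1-disubstituted exocyclic alkene reacts much faster than the vinyl group, and the reagent comes from the α face because the β face is screened by the axial C10 methyl, so oxygen is placed α at C8.

Step 16
Reactants: 24 (13R)-8α,17-epoxy-13-[(triethylsilyl)oxy]labd-14-en-6α-ol
Product: 25 (13R)-13-[(triethylsilyl)oxy]labd-14-ene-6α,8α-diol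
Conditions: LiAlH4, THF, 0 °C to rt
Reagents that add atoms: none
Why: Hydride opens the epoxide at the primary carbon C17 (reductive epoxide opening, SN2), which becomes the β-methyl and leaves the 8α tertiary hydroxyl; the C8 configuration is the one set in step 15.

Step 17
Reactants: 25 (13R)-13-[(triethylsilyl)oxy]labd-14-ene-6α,8α-diol; 26 angelic acid
Product: 28 (13R)-8α-hydroxy-13-[(triethylsilyl)oxy]labd-14-en-6α-yl (Z)-2-methylbut-2-enoate, via mixed anhydride 27 (not isolated)
Conditions: 26, 2,4,6-trichlorobenzoyl chloride, Et3N, toluene, rt; then 25, 80 °C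
Reagents that add atoms: none
Why: Yamaguchi esterification through the 2,4,6-trichlorobenzoic mixed anhydride without a nucleophilic catalyst, the protocol that transfers angeloyl groups with retention of the Z geometry. Only the secondary 6α-hydroxyl reacts, the C8 hydroxyl being tertiary and the C13 one silylated.

Step 18
Reactants: 28 (13R)-8α-hydroxy-13-[(triethylsilyl)oxy]labd-14-en-6α-yl (Z)-2-methylbut-2-enoate
Product: 29 (13R)-8α,13-dihydroxylabd-14-en-6α-yl (Z)-2-methylbut-2-enoate (CNP0203829.1)
Conditions: Bu4NF, AcOH, THF, 0 °C to rt
Reagents that add atoms: none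
Why: Fluoride cleavage of the tertiary TES ether, buffered with acetic acid so that the angelate is neither hydrolysed nor isomerised and the allylic carbinol never meets strong acid.

## Compound list

1 | 2,2,6-trimethylcyclohexanone | CC1CCCC(C)(C)C1=O | starting material
2 | allyl chloroformate | C=CCOC(Cl)=O | starting material
3 | allyl 2,6,6-trimethylcyclohex-1-en-1-yl carbonate | C=CCOC(=O)OC1=C(C)CCCC1(C)C | intermediate
4 | (2R)-2,6,6-trimethyl-2-(prop-2-en-1-yl)cyclohexan-1-one | C=CC[C@@]1(C)CCCC(C)(C)C1=O | intermediate
5 | (4R)-4,8,8-trimethyl-4-(prop-2-en-1-yl)-1-oxaspiro[2.5]octane, both spiro epimers | C=CC[C@@]1(C)CCCC(C)(C)C12CO2 | intermediate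
6 | 2-[(4R)-4,8,8-trimethyl-1-oxaspiro[2.5]octan-4-yl]acetaldehyde, both spiro epimers | O=CC[C@@]1(C)CCCC(C)(C)C12CO2 | intermediate (not isolated)
7 | 2-[(4R)-4,8,8-trimethyl-1-oxaspiro[2.5]octan-4-yl]acetonitrile, both spiro epimers | N#CC[C@@]1(C)CCCC(C)(C)C12CO2 | intermediate
8 | 2-[(1R)-2-formyl-1,3,3-trimethylcyclohexyl]acetonitrile, both C2 epimers | N#CC[C@@]1(C)CCCC(C)(C)C1C=O | intermediate (not isolated)
9 | 2-[(1R)-2-(hydroxymethyl)-1,3,3-trimethylcyclohexyl]acetonitrile, both C2 epimers | N#CC[C@@]1(C)CCCC(C)(C)C1CO | intermediate
10 | (R)-linalool, (3R)-3,7-dimethylocta-1,6-dien-3-ol | C=C[C@](C)(O)CCC=C(C)C | starting material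
11 | triethyl{[(3R)-3,7-dimethylocta-1,6-dien-3-yl]oxy}silane | C=C[C@](C)(O[Si](CC)(CC)CC)CCC=C(C)C | intermediate
12 | (4R)-4-methyl-4-[(triethylsilyl)oxy]hex-5-enal | C=C[C@](C)(O[Si](CC)(CC)CC)CCC=O | intermediate (not isolated)
13 | (4R)-4-methyl-4-[(triethylsilyl)oxy]hex-5-enoic acid | C=C[C@](C)(O[Si](CC)(CC)CC)CCC(=O)O | intermediate
14 | 2-thioxopyridin-1(2H)-yl (4R)-4-methyl-4-[(triethylsilyl)oxy]hex-5-enoate | C=C[C@](C)(O[Si](CC)(CC)CC)CCC(=O)On1ccccc1=S | intermediate (not isolated)
15 | triethyl{[(3R)-5-iodo-3-methylpent-1-en-3-yl]oxy}silane | C=C[C@](C)(O[Si](CC)(CC)CC)CCI | intermediate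
16 | (5R)-2-[(1R)-2-(hydroxymethyl)-1,3,3-trimethylcyclohexyl]-5-methyl-5-[(triethylsilyl)oxy]hept-6-enenitrile, epimers at chain C2 and ring C2 | C=C[C@](C)(O[Si](CC)(CC)CC)CCC(C#N)[C@@]1(C)CCCC(C)(C)C1CO | intermediate
17 | (6R)-3-[(1R)-2-(hydroxymethyl)-1,3,3-trimethylcyclohexyl]-6-methyl-6-[(triethylsilyl)oxy]oct-7-en-2-imine, epimer mixture | C=C[C@](C)(O[Si](CC)(CC)CC)CCC(C(C)=N)[C@@]1(C)CCCC(C)(C)C1CO | intermediate (not isolated)
18 | (6R)-3-[(1S)-2-(hydroxymethyl)-1,3,3-trimethylcyclohexyl]-6-methyl-6-[(triethylsilyl)oxy]oct-7-en-2-one, epimer mixture, with its cyclic hemiketal | C=C[C@](C)(O[Si](CC)(CC)CC)CCC(C(C)=O)[C@@]1(C)CCCC(C)(C)C1CO | intermediate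
19 | (2S)-2,6,6-trimethyl-2-[(6R)-6-methyl-2-oxo-6-[(triethylsilyl)oxy]oct-7-en-3-yl]cyclohexane-1-carbaldehyde, epimers at C5 and C9 (labdane numbering) | C=C[C@](C)(O[Si](CC)(CC)CC)CCC(C(C)=O)[C@@]1(C)CCCC(C)(C)C1C=O | intermediate (key-step precursor)
20 | (13R)-6α-hydroxy-13-[(triethylsilyl)oxy]-17-norlabd-14-en-8-one | C=C[C@](C)(O[Si](CC)(CC)CC)CC[C@@H]1[C@@]2(C)CCCC(C)(C)[C@@H]2[C@@H](O)CC1=O | intermediate (key-step product)
21 | (13R)-13-[(triethylsilyl)oxy]-6α-[(trimethylsilyl)oxy]-17-norlabd-14-en-8-one | C=C[C@](C)(O[Si](CC)(CC)CC)CC[C@@H]1[C@@]2(C)CCCC(C)(C)[C@@H]2[C@@H](O[Si](C)(C)C)CC1=O | intermediate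
22 | (13R)-13-[(triethylsilyl)oxy]-6α-[(trimethylsilyl)oxy]labda-8(17),14-diene | C=C[C@](C)(O[Si](CC)(CC)CC)CC[C@@H]1[C@@]2(C)CCCC(C)(C)[C@@H]2[C@@H](O[Si](C)(C)C)CC1=C | intermediate (not isolated)
23 | (13R)-13-[(triethylsilyl)oxy]labda-8(17),14-dien-6α-ol | C=C[C@](C)(O[Si](CC)(CC)CC)CC[C@@H]1[C@@]2(C)CCCC(C)(C)[C@@H]2[C@@H](O)CC1=C | intermediate
24 | (13R)-8α,17-epoxy-13-[(triethylsilyl)oxy]labd-14-en-6α-ol | C=C[C@](C)(O[Si](CC)(CC)CC)CC[C@@H]1[C@@]2(C)CCCC(C)(C)[C@@H]2[C@@H](O)C[C@@]13OC3 | intermediate
25 | (13R)-13-[(triethylsilyl)oxy]labd-14-ene-6α,8α-diol | C=C[C@](C)(O[Si](CC)(CC)CC)CC[C@@H]1[C@@]2(C)CCCC(C)(C)[C@@H]2[C@@H](O)C[C@@]1(C)O | intermediate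
26 | angelic acid, (Z)-2-methylbut-2-enoic acid | C/C=C(/C)C(=O)O | starting material
27 | (Z)-2-methylbut-2-enoic 2,4,6-trichlorobenzoic anhydride | C/C=C(/C)C(=O)OC(=O)c1c(Cl)cc(Cl)cc1Cl | intermediate (not isolated)
28 | (13R)-8α-hydroxy-13-[(triethylsilyl)oxy]labd-14-en-6α-yl (Z)-2-methylbut-2-enoate | C=C[C@](C)(O[Si](CC)(CC)CC)CC[C@@H]1[C@@]2(C)CCCC(C)(C)[C@@H]2[C@@H](OC(=O)/C(C)=C\C)C[C@@]1(C)O | intermediate
29 | (13R)-8α,13-dihydroxylabd-14-en-6α-yl (Z)-2-methylbut-2-enoate, (5S,6S,8R,9R,10S,13R) | C=C[C@](C)(O)CC[C@@H]1[C@@]2(C)CCCC(C)(C)[C@@H]2[C@@H](OC(=O)/C(C)=C\C)C[C@@]1(C)O | target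

## Step count and uncertain steps

Total: 18 steps. Longest linear sequence: 15 steps (steps 1 to 5 and 9 to 18); the chain fragment (steps 6 to 8) joins at step 9.

**Step 12 (key step).** Two processes can go wrong. Equilibration at C5 may be incomplete, because it needs retro-aldol opening and exchange of a very hindered aldehyde α-hydrogen, so cis-fused aldols may persist. The aldols may also lose water by E1cB, fastest for isomers with an axial hydroxyl. The fallback sets out from 19 and accepts the dehydration. KOH in MeOH at 60 °C gives the enone (13R)-13-[(triethylsilyl)oxy]-17-norlabda-6,14-dien-8-one F1, in which C5 is γ to the carbonyl and equilibrates through the dienolate, and C9 through the enolate. Nucleophilic epoxidation (H2O2, NaOH, MeOH, 0 °C) should come from the α face, away from the two syn-axial methyl groups, and give (13R)-6α,7α-epoxy-13-[(triethylsilyl)oxy]-17-norlabd-14-en-8-one F2. SmI2 in THF/MeOH at −78 °C cleaves the C7–O bond and returns to the route at 20. Enone formed as a by-product of step 12 can be recycled the same way.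

**Step 10.** Methyllithium may deprotonate C9 instead of adding to the hindered nitrile, or the neighbouring alkoxide may close onto the nitrile, so conversion to the ketone stalls. The fallback sets out from 16 and builds the methyl ketone through the aldehyde. i-Bu2AlH (toluene, −78 °C, tartrate work-up) gives the hydroxy aldehyde as its lactol, 4a,8,8-trimethyl-4-[(3R)-3-methyl-3-[(triethylsilyl)oxy]pent-4-en-1-yl]octahydro-1H-isochromen-3-ol F3. MeMgBr (THF, 0 °C) opens it to (6R)-3-[(1S)-2-(hydroxymethyl)-1,3,3-trimethylcyclohexyl]-6-methyl-6-[(triethylsilyl)oxy]oct-7-en-2-ol F4. A Swern oxidation ((COCl)2, DMSO, Et3N, −78 °C), which activates both hydroxyls before either carbonyl forms, returns to the route at 19.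

**Step 3.** Addition of the ylide to a ketone flanked by two quaternary carbons may be slower than decomposition of the ylide. The fallback sets out from 4 and reaches the same epoxide through an alkene. MeLi (Et2O, 0 °C) adds to the non-enolisable ketone to give (2R)-1,2,6,6-tetramethyl-2-(prop-2-en-1-yl)cyclohexan-1-ol F5. Syn-elimination with Burgess reagent (benzene, 50 °C), possible only toward the methyl group, gives (1R)-1,3,3-trimethyl-2-methylidene-1-(prop-2-en-1-yl)cyclohexane F6. One equivalent of mCPBA (NaHCO3, CH2Cl2, 0 °C) epoxidises the more electron-rich 1,1-disubstituted alkene and returns to the route at 5.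

**Step 14.** The basic ylide may enolise the ketone toward C7 and expel the silyloxy group, or methylenation may be slow. The fallback sets out from 21 and uses a Peterson olefination. The non-basic reagent from Me3SiCH2Li and CeCl3 (THF, −78 °C) adds to give (13R)-8-[(trimethylsilyl)methyl]-13-[(triethylsilyl)oxy]-6α-[(trimethylsilyl)oxy]-17-norlabd-14-en-8-ol F7. KH in THF eliminates it to 22, and the methanolysis of step 14 then returns to the route at 23.

**Step 17.** Z-to-E isomerisation of the angeloyl group during activation, or slow acylation of the hindered 6α-hydroxyl, would give tiglate or leave diol. The fallback sets out from 25 and builds the Z alkene on the ester. Acylation with 2-[bis(2,2,2-trifluoroethoxy)phosphoryl]propanoic acid (DCC, DMAP, CH2Cl2) gives (13R)-8α-hydroxy-13-[(triethylsilyl)oxy]labd-14-en-6α-yl 2-[bis(2,2,2-trifluoroethoxy)phosphoryl]propanoate F8. Still–Gennari olefination with acetaldehyde (KN(SiMe3)2, 18-crown-6, THF, −78 °C) gives the Z-configured ester and returns to the route at 28.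

## Further compounds

F1 | step 12 | (13R)-13-[(triethylsilyl)oxy]-17-norlabda-6,14-dien-8-one | C=C[C@](C)(O[Si](CC)(CC)CC)CC[C@@H]1[C@@]2(C)CCCC(C)(C)[C@@H]2C=CC1=O
F2 | step 12 | (13R)-6α,7α-epoxy-13-[(triethylsilyl)oxy]-17-norlabd-14-en-8-one | C=C[C@](C)(O[Si](CC)(CC)CC)CC[C@@H]1[C@@]2(C)CCCC(C)(C)[C@@H]2[C@H]3O[C@H]3C1=O
F3 | step 10 | 4a,8,8-trimethyl-4-[(3R)-3-methyl-3-[(triethylsilyl)oxy]pent-4-en-1-yl]octahydro-1H-isochromen-3-ol (lactol; ring-fusion carbon 4a configured as C10 of 16; other ring centres as mixtures) | C=C[C@](C)(O[Si](CC)(CC)CC)CCC1C(O)OCC2C(C)(C)CCC[C@]12C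
F4 | step 10 | (6R)-3-[(1S)-2-(hydroxymethyl)-1,3,3-trimethylcyclohexyl]-6-methyl-6-[(triethylsilyl)oxy]oct-7-en-2-ol (epimer mixture) | C=C[C@](C)(O[Si](CC)(CC)CC)CCC(C(C)O)[C@@]1(C)CCCC(C)(C)C1CO
F5 | step 3 | (2R)-1,2,6,6-tetramethyl-2-(prop-2-en-1-yl)cyclohexan-1-ol (both C1 epimers) | C=CC[C@@]1(C)CCCC(C)(C)C1(C)O
F6 | step 3 | (1R)-1,3,3-trimethyl-2-methylidene-1-(prop-2-en-1-yl)cyclohexane | C=CC[C@@]1(C)CCCC(C)(C)C1=C
F7 | step 14 | (13R)-8-[(trimethylsilyl)methyl]-13-[(triethylsilyl)oxy]-6α-[(trimethylsilyl)oxy]-17-norlabd-14-en-8-ol (C8 epimers) | C=C[C@](C)(O[Si](CC)(CC)CC)CC[C@@H]1[C@@]2(C)CCCC(C)(C)[C@@H]2[C@@H](O[Si](C)(C)C)CC1(O)C[Si](C)(C)C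
F8 | step 17 | (13R)-8α-hydroxy-13-[(triethylsilyl)oxy]labd-14-en-6α-yl 2-[bis(2,2,2-trifluoroethoxy)phosphoryl]propanoate | C=C[C@](C)(O[Si](CC)(CC)CC)CC[C@@H]1[C@@]2(C)CCCC(C)(C)[C@@H]2[C@@H](OC(=O)C(C)P(=O)(OCC(F)(F)F)OCC(F)(F)F)C[C@@]1(C)O
A1 | alternative 1 | (1S)-3-ethenyl-2,4,4-trimethylcyclohex-2-en-1-yl but-2-ynoate | CC#CC(=O)O[C@H]1CCC(C)(C)C(C=C)=C1C
A2 | alternative 1 | tricyclic dienyl lactone (C5=C6, C8=C9, lactone C1–O–C11) | CC1=C2C(=O)O[C@H]3CCC(C)(C)C(=CC1)[C@@]23C
A3 | alternative 2 | 4-methyl-4-[(triethylsilyl)oxy]-6-(2,6,6-trimethylcyclohex-1-en-1-yl)oxan-2-one (silyloxy and cyclohexenyl groups trans) | O=C1C[C@](C)(O[Si](CC)(CC)CC)C[C@H](O1)C1=C(C)CCCC1(C)C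
A4 | alternative 2 | 8-[(triethylsilyl)oxy]drim-5-en-11-oic acid, 9-epi (carboxyl α) | OC(=O)[C@H]1[C@@]2(C)CCCC(C)(C)C2=CC[C@@]1(C)O[Si](CC)(CC)CC
A5 | alternative 3 | 2,6-dimethyl-1,4-benzoquinone | CC1=CC(=O)C=C(C)C1=O
A6 | alternative 3 | 4-methylpenta-1,3-diene | C=CC=C(C)C
A7 | alternative 3 | cis-fused quinone Diels–Alder adduct (quaternary C10 as in the target, 5β-H) | O=C1[C@@]2(C)CC=CC(C)(C)[C@H]2C(=O)C=C1C
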